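**Remarks on the chemistry**
- Ring numbering used throughout: C1 is the quaternary carbinol carbon, C1′ its exocyclic CH2, C2=C3 the alkene, C4 the benzoyloxy carbon, C5 and C6 the secondary carbinols; O-numbers follow the carbons.
- The configurations of 20, 22 and 23 were re-derived atom by atom and agree with one another (23 is 1S,4R,5S,6S). No structural correction was needed; what is changed is the way to 20.
- Compounds 18–20 are handled as mixtures of C2 epimers and enol-ester E/Z isomers (one isomer drawn). Lactols 3, 5 and 7 are anomer mixtures (anomeric carbon left undefined in the SMILES).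

## Structural features

The target 23 is a single cyclohexene ring whose six carbons carry five oxygen functions: a tertiary carbinol at C1 that also bears the CH2OBz arm (C1′), the C2=C3 alkene, an allylic benzoate at C4 and secondary hydroxyls at C5 and C6. The four stereocentres C4, C5, C6 and C1 are contiguous: O4/O5 are cis, O5/O6 trans, O6/O1 cis, and C1′ lies on the same face as O4. The benzoates sit next to free hydroxyls, so base promotes acyl migration (O4 to the cis O5, O1′ to O1 or O6), and the C4 benzoate is allylic and ionisable. The 1,6-diol containing a tertiary carbinol can eliminate toward an arene under forcing acid or base. The real difficulty is threefold: the quaternary C1 must be set relative to C6, a cis C4/C5 pair must stand beside a trans C5/C6 pair, and five oxygens must be told apart so that only O1′ and O4 are acylated. The key step exploits the array C5(OH)–C4(OBz)–C3=C2, which is the 1-ene-3,4-diol monoester that a γ-acyloxyallyl metal gives with an aldehyde. Because C2 is joined back to C5 through C1 and C6, the same C4–C5 bond formation closes the ring. The cis O1/O6 pair can share an acetonide, which holds C2 and C5 on one side of a dioxolane.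

## Logic of the disconnections

**23 ⇒ 22.** The two ketal C–O bonds (O1–CMe2, O6–CMe2) are cut. O1/O6 is the only hydroxyl pair of 23 that can share a five-membered acetal, and masking it leaves a last step that touches no C–C bond and no stereocentre. The forward hydrolysis must be mild enough to leave both benzoates where they are.

**22 ⇒ 20 (through 21).** The C4–C5 bond is cut. This removes the ring and two stereocentres at once, leaves the O4 benzoate already in place, and gives an acyclic precursor with only C1 and C6 stereogenic. The forward step must attack through C4 (not C2), give C4/C5 cis and C5/C6 trans, and outrun loss of O1 from the C2-metallated form.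

**20 ⇒ 19 ⇒ 18.** No skeletal bond is cut; C5 is taken back from aldehyde to alcohol and then to its silyl ether (O5–Si bond). The aldehyde cannot be present when the acyl bromide is used, so C5 must be unmasked last. Both forward operations must be near-neutral and non-nucleophilic because the allylic bromide and the enol ester are already present.

**18 ⇒ 15 + 16 (through 17).** The C2–Br bond and the O4–acyl bond are cut; both come from the one reagent 16 adding across the enal 15. The gain is a simple (E)-enal. The forward step must tolerate the ketal and the silyl ether and must allow the allylic shift of bromide from C4 to C2.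

**15 ⇒ 13 ⇒ 11 ⇒ 9.** The aldehyde is returned to its cyclic acetal, the O1′–benzoyl bond is cut (reagent 12) and the O5–Si bond is cut (reagent 10). This reduces the problem to a diol with two primary hydroxyls. The forward sequence must tell the less hindered O5 from the neopentyl O1′.

**9 ⇒ 7 + 8.** The C2=C3 bond is cut by a Wittig disconnection; C3 and C4 come from the two-carbon salt 8 with C4 masked as an acetal. Opening the lactol 7 frees O5 at the same time. The forward olefination must work on a hindered lactol and must give a product that cannot undergo oxa-Michael closure.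

**7 ⇒ 5 + 6.** The C1–C1′ bond is cut by an aldol disconnection to formaldehyde 6. The quaternary C1 is then fixed by the ring: only the epimer that can re-close to the cis-fused lactol survives, and the acetonide already sits on O1/O6. An entry by acetylide addition to a protected ketotetrose was weighed and not used, because chelation by the dioxolane oxygen would steer the nucleophile to the wrong face for the cis O1/O6 pair and the acetonide would sit on O5/O6. The forward aldol must stop before crossed Cannizzaro reduction.

**5 ⇒ 3 ⇒ 1 (+ 2).** In the forward sense the C1–C2 bond of the pentose is cleaved and its C1 lost. Pentose C3 and C4 of the abundant sugar 1 already carry the configurations needed at C1 and C6, and their cis relation allows the acetonide from 2 to go on selectively. The forward steps must protect only O3/O4 and cleave only the remaining 1,2-diol.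

## Other disconnections considered

**Alternative 1:** The C4–O and C5–O bonds are traced back to an arene: bromobenzene A1 would be oxidised by whole cells expressing toluene dioxygenase to the cis-diene-diol A2.
- Forward key step and mapping: with the bromine on C3, the two carbinol carbons of A2 have the configuration needed at C4 and C5 of 23. The C2=C3 alkene is then already present as the bromoalkene, and the other diene bond is C1=C6.
- In its favour: the carbocycle exists from the first step, two stereocentres are set absolutely by an enzyme from a cheap arene, the two alkenes are electronically distinct, and dihydroxylation of C1=C6 anti to O5 would give the trans O5/O6 relation.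
- Against it here: C1 arrives as an unsubstituted CH, so the C1′ carbon has to be added to a C1 ketone with facial control. O4 and O5 are born together and both secondary, so placing a single benzoate on O4 needs extra differentiation. The bromine must be removed reductively next to an allylic ester, and fermentation capacity is required.
- Comparison: on security of the ring and of the C4/C5 configuration, and on using only established reaction types, this route is the better one. The chosen plan is better at C1 and C6 (sugar plus ring constraint) and delivers the O4 benzoate regiospecifically. Step economy is about equal (ten to twelve operations either way).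

**Alternative 2:** The C1–C6 and C4–C5 bonds are cut together, returning the ring to 3-hydroxy-2-pyrone A3 as diene and (E)-hex-3-ene-2,5-dione A4 as dienophile.
- Forward key step: a cinchona-alkaloid base would form the pyronolate of A3 and guide its [4+2] addition to A4, giving the bridged lactone A5. In A5 the bridgehead C1 carries its hydroxyl, the lactone carbonyl is the future C1′, the lactone oxygen sits on C4, and the acetyl groups on C5 and C6 are trans.
- In its favour: two ring bonds and all four stereocentres are formed in one catalytic step from achiral materials. The lactone bridge hard-wires the cis relation of C1′ and O4 (the two oxygens that end up benzoylated), and the trans C5/C6 relation comes from the alkene geometry.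
- Against it here: both acetyls must become hydroxyls by double Baeyer–Villiger oxidation next to a strained alkene. One of two possible placements of the acetyls relative to the alkene bridge must be obtained. After lactone reduction five oxygens have to be told apart so that only O1′ and O4 carry benzoates, which means acetate/benzoate exchanges beside cis-hydroxyls. The bicyclic lactone can also lose CO2 on warming.
- Comparison: on step economy (roughly seven operations against twelve) and on stereocentres set per step the alternative is the better one. Its key step is a known catalytic cycloaddition type whereas step 11 is not, which is also a point for the alternative. The chosen plan is stronger on oxygen differentiation, since each oxygen enters in its final state, and it takes its absolute configuration from a sugar and not from a catalyst.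

**Alternative 3:** The C5–O and C6–O bonds are traced to an oxirane and the ring to the achiral p-quinol A6, whose two enones are enantiotopic.
- Forward key step: a chiral cinchona-derived amine or ammonium catalyst with a nucleophilic peroxide would epoxidise one enone on the face of the C1 hydroxyl to give A7. C1 becomes stereogenic by desymmetrisation and C6–O is cis to O1. Ketone reduction and O4 benzoylation would follow, and the O4 benzoate would open the oxirane at C5 from the opposite face through a dioxolanylium ion, giving cis O4/O5 with O5 trans to O6.
- In its favour: it is very short, the C1′ benzoate is present from the start, and one stereochemical decision is relayed to all four centres by hydroxyl-directed epoxidation and neighbouring-group opening.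
- Against it here: selection between enantiotopic enones is less secure than chiral-pool control. Hydride must reach C4 from the oxirane face. Collapse of the dioxolanylium ion can leave the ester on O5 and not on O4. The quinol-type tertiary carbinol is prone to rearrangement and aromatisation.
- Comparison: the alternative is better on step count (about six operations) and on atom economy. The two plans are about equal in that each rests on one step whose selectivity is unproven for this substrate class. The chosen plan is better on the final position of the O4 benzoate and on the absolute configuration at C1 and C6.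

Key step: step 11

## Route

Step 1
Reactants: 1 L-arabinose; 2 2,2-dimethoxypropane
Product: 3 3,4-O-isopropylidene-β-L-arabinopyranose
Conditions: 2 (1.5 equiv), TsOH·H2O (cat.), DMF, rt
Reagents that add atoms: 2,2-dimethoxypropane (2), COC(C)(C)OC
Why: Acid-catalysed transketalisation takes the only cis-vicinal diol of the pyranose (O3/O4) and leaves the 1,2-diol free for cleavage; no stereocentre is touched.

Step 2
Reactants: 3
Product: 5 2,3-O-isopropylidene-L-erythrofuranose, via formate ester 4 (not isolated)
Conditions: NaIO4, H2O, 0 °C → rt; then Na2CO3, rt
Reagents that add atoms: none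
Why: Malaprade glycol cleavage of the pentose C1–C2 bond turns pentose C2 into the tetrose aldehyde and C1 into a formate on O5; mild base hydrolyses the formate and the hydroxy aldehyde closes to the cis-fused lactol. Pentose C3 and C4 become C1 and C6 of the target numbering unchanged.

Step 3
Reactants: 5; 6 formaldehyde
Product: 7 2-C-(hydroxymethyl)-2,3-O-isopropylidene-L-erythrofuranose
Conditions: 37% aq. CH2O, K2CO3 (0.3 equiv), MeOH, 65 °C
Reagents that add atoms: formaldehyde (6), C=O
Why: Crossed aldol of the open-chain aldehyde enolate with formaldehyde, a known hydroxymethylation of 2,3-O-isopropylidene furanose lactols. The aldol is reversible and only the C1 epimer whose aldehyde is cis to C5 on the dioxolane can re-close to the stable cis-fused lactol, so CH2OH replaces H at C1 with retention and the C1/C6 relation of the target is fixed.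

Step 4
Reactants: 7; 8 (1,3-dioxolan-2-ylmethyl)triphenylphosphonium bromide
Product: 9 [(4S,5S)-4-[(Z)-2-(1,3-dioxolan-2-yl)ethenyl]-2,2-dimethyl-1,3-dioxolane-4,5-diyl]dimethanol (Z-rich)
Conditions: 8 (3.5 equiv), KOtBu (3.4 equiv), THF, 0 °C → rt
Reagents that add atoms: (1,3-dioxolan-2-ylmethyl)triphenylphosphonium bromide (8), [Br-].C1COC(C[P+](c2ccccc2)(c2ccccc2)c2ccccc2)O1
Why: Wittig olefination of the lactol through its open hydroxy-aldehyde form with a non-stabilised two-carbon ylide that carries C4 as an acetal; excess ylide absorbs the two hydroxyl protons. Unlike an enal or enoate, the product cannot be closed by oxa-Michael addition of the liberated O5.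

Step 5
Reactants: 9; 10 tert-butyl(chloro)diphenylsilane
Product: 11 {(4S,5S)-5-[(tert-butyldiphenylsilyloxy)methyl]-4-[(Z)-2-(1,3-dioxolan-2-yl)ethenyl]-2,2-dimethyl-1,3-dioxolan-4-yl}methanol
Conditions: TBDPSCl (1.05 equiv), imidazole, CH2Cl2, −20 → 0 °C
Reagents that add atoms: tert-butyl(chloro)diphenylsilane (10), CC(C)(C)[Si](Cl)(c1ccccc1)c1ccccc1
Why: Silylation with a bulky chlorosilane should distinguish the C5 hydroxyl (next to a CH) from the neopentyl C1′ hydroxyl (next to quaternary C1). TBDPS is chosen because it resists the acyl bromide and Lewis acid of step 8.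

Step 6
Reactants: 11; 12 benzoyl chloride
Product: 13 {(4S,5S)-5-[(tert-butyldiphenylsilyloxy)methyl]-4-[(Z)-2-(1,3-dioxolan-2-yl)ethenyl]-2,2-dimethyl-1,3-dioxolan-4-yl}methyl benzoate
Conditions: BzCl, pyridine, DMAP (cat.), CH2Cl2, 0 °C → rt
Reagents that add atoms: benzoyl chloride (12), O=C(Cl)c1ccccc1
Why: DMAP-catalysed acylation of the remaining neopentyl primary alcohol installs the C1′ benzoate of the target early; it is inert to every later step.

Step 7
Reactants: 13
Product: 15 {(4S,5S)-5-[(tert-butyldiphenylsilyloxy)methyl]-2,2-dimethyl-4-[(E)-3-oxoprop-1-enyl]-1,3-dioxolan-4-yl}methyl benzoate, via (Z)-enal 14 (not isolated)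
Conditions: TsOH·H2O (cat.), acetone/H2O (20:1), rt
Reagents that add atoms: water, O
Why: Acid-catalysed hydrolysis/transacetalisation of the allylic dioxolane, which ionises far more readily than the hindered ring acetonide (itself protected by the acetone solvent), unmasks the enal. The (Z)-enal equilibrates to the (E)-isomer under the same acid, and the geometry is in any case irrelevant for step 8.

Step 8
Reactants: 15; 16 benzoyl bromide
Product: 18 {(4S,5S)-4-[(E)-3-(benzoyloxy)-1-bromoprop-2-enyl]-5-[(tert-butyldiphenylsilyloxy)methyl]-2,2-dimethyl-1,3-dioxolan-4-yl}methyl benzoate (C2 epimers, E/Z), via 1,2-adduct 17 (not isolated)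
Conditions: BzBr (1.2 equiv), ZnBr2 (2 mol%), CH2Cl2, −20 → 0 °C
Reagents that add atoms: benzoyl bromide (16), O=C(Br)c1ccccc1
Why: Addition of an acyl bromide to an α,β-unsaturated aldehyde: O-acylation and bromide capture give the 1-bromoallyl benzoate 17, which rearranges by Lewis-acid-assisted allylic transposition to the 3-bromo-1-propenyl benzoate, the established way to γ-acyloxyallyl bromides. Both C2 epimers and both enol-ester isomers are usable, any residual 17 would feed the same allylindium, and the low temperature with only catalytic ZnBr2 is meant to spare the acetonide and the silyl ether.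

Step 9
Reactants: 18
Product: 19 {(4S,5S)-4-[(E)-3-(benzoyloxy)-1-bromoprop-2-enyl]-5-(hydroxymethyl)-2,2-dimethyl-1,3-dioxolan-4-yl}methyl benzoate (C2 epimers, E/Z)
Conditions: HF·pyridine, THF, 0 °C → rt
Reagents that add atoms: none
Why: Fluoride-mediated cleavage of the primary silyl ether under weakly acidic, non-basic conditions with no free nucleophile, which should leave the enol benzoate, the allylic bromide, the alkyl benzoate and the acetonide intact.

Step 10
Reactants: 19
Product: 20 {(4S,5R)-4-[(E)-3-(benzoyloxy)-1-bromoprop-2-enyl]-5-formyl-2,2-dimethyl-1,3-dioxolan-4-yl}methyl benzoate (C2 epimers, E/Z; the formyl group is cis to the bromoallyl chain on the dioxolane)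
Conditions: Dess–Martin periodinane, CH2Cl2, 0 °C → rt
Reagents that add atoms: none
Why: Dess–Martin oxidation of the primary alcohol under near-neutral conditions gives the α-alkoxy aldehyde without epimerising C6 or disturbing the bromide; the aldehyde is used at once.

Step 11
Reactants: 20
Product: 22 1,6-O-isopropylidene acetal of 23 (cis-fused dioxolane on O1/O6; O4 benzoate and O5 hydroxyl cis to each other and trans to the dioxolane oxygens; 1S,4R,5R,6S in the ring numbering, C5 changing descriptor but not configuration on deprotection), via allylindium 21 (not isolated)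
Conditions: In powder (3 equiv), THF/sat. aq. NH4Cl (4:1), 0.005 M, rt, sonication
Reagents that add atoms: none
Why: Proposed new method: zerovalent indium inserts into the allylic C2–Br bond to give allylindium 21, whose C2 configuration and C3=C4 geometry are labile through metallotropic shifts, so both C2 epimers, both enol-ester isomers and any allylic regioisomer converge; the γ-carbon C4 then adds to the C5 aldehyde with allylic transposition, forming C4–C5 and the C2=C3 bond. The closest known reactions are the intermolecular indium- or zinc-mediated addition of 3-bromo-1-propenyl benzoate to aldehydes, which gives 1-ene-3,4-diol monobenzoates, and Barbier-type ring closures of simple allyl halides onto tethered aldehydes; new here is that the γ-acyloxyallyl unit itself lies inside the ring being closed. The six-membered ring closes by attack of the allyl terminus on the exocyclic carbonyl (6-exo-trig at C5, all three allyl carbons ending endocyclic), which is easy because the cis-dioxolane holds C2 and C5 on the same side. At C4, C1 must take the inside position of the allyl unit to give the ring (Z)-alkene, so the benzoate takes the outside (E) position, and a closed transition state with indium bridging C2 and the aldehyde oxygen then places O4 cis to O5. At C5, with the indium-bound carbonyl oxygen turned away from the dioxolane oxygen O6 (dipole-opposed, and not chelated in the aqueous medium), the new hydroxyl falls trans to O6. The step needs γ- over α-attack (only γ-attack gives an unstrained ring), cyclisation over dimerisation (high dilution), addition faster than β-elimination of O1 from the C2-metallated form (indium is far less prone to this than zinc), and a buffered medium so that the new O5 alkoxide is protonated before it can take the benzoate from O4.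

Step 12
Reactants: 22
Product: 23 [(1S,4R,5S,6S)-4-(benzoyloxy)-1,5,6-trihydroxycyclohex-2-en-1-yl]methyl benzoate
Conditions: AcOH/H2O (4:1), 50 °C
Reagents that add atoms: none
Why: Acid-catalysed hydrolysis of the isopropylidene ketal frees O1 and O6; benzoates do not migrate or cleave under weak aqueous acid, and no stereocentre is involved.

## Compound list

1 | L-arabinose (aldehydo form drawn) | O=C[C@H](O)[C@@H](O)[C@@H](O)CO | starting material
2 | 2,2-dimethoxypropane | COC(C)(C)OC | starting material
3 | 3,4-O-isopropylidene-β-L-arabinopyranose | OC1OC[C@@H]2OC(C)(C)O[C@@H]2[C@H]1O | intermediate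
4 | 4-O-formyl-2,3-O-isopropylidene-L-erythrose (not isolated) | O=COC[C@@H]1OC(C)(C)O[C@@H]1C=O | intermediate
5 | 2,3-O-isopropylidene-L-erythrofuranose | OC1OC[C@@H]2OC(C)(C)O[C@H]12 | intermediate
6 | formaldehyde | C=O | starting material
7 | 2-C-(hydroxymethyl)-2,3-O-isopropylidene-L-erythrofuranose | OC1OC[C@@H]2OC(C)(C)O[C@]12CO | intermediate
8 | (1,3-dioxolan-2-ylmethyl)triphenylphosphonium bromide | [Br-].C1COC(C[P+](c2ccccc2)(c2ccccc2)c2ccccc2)O1 | starting material
9 | [(4S,5S)-4-[(Z)-2-(1,3-dioxolan-2-yl)ethenyl]-2,2-dimethyl-1,3-dioxolane-4,5-diyl]dimethanol | OC[C@@H]1OC(C)(C)O[C@]1(CO)/C=C\C1OCCO1 | intermediate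
10 | tert-butyl(chloro)diphenylsilane | CC(C)(C)[Si](Cl)(c1ccccc1)c1ccccc1 | starting material
11 | O5-TBDPS ether of 9 | CC(C)(C)[Si](OC[C@@H]1OC(C)(C)O[C@]1(CO)/C=C\C1OCCO1)(c1ccccc1)c1ccccc1 | intermediate
12 | benzoyl chloride | O=C(Cl)c1ccccc1 | starting material
13 | O1′-benzoate of 11 | CC(C)(C)[Si](OC[C@@H]1OC(C)(C)O[C@]1(COC(=O)c1ccccc1)/C=C\C1OCCO1)(c1ccccc1)c1ccccc1 | intermediate
14 | (Z)-enal, {(4S,5S)-5-[(TBDPS-oxy)methyl]-2,2-dimethyl-4-[(Z)-3-oxoprop-1-enyl]-1,3-dioxolan-4-yl}methyl benzoate (not isolated) | CC(C)(C)[Si](OC[C@@H]1OC(C)(C)O[C@]1(COC(=O)c1ccccc1)/C=C\C=O)(c1ccccc1)c1ccccc1 | intermediate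
15 | (E)-enal, {(4S,5S)-5-[(TBDPS-oxy)methyl]-2,2-dimethyl-4-[(E)-3-oxoprop-1-enyl]-1,3-dioxolan-4-yl}methyl benzoate | CC(C)(C)[Si](OC[C@@H]1OC(C)(C)O[C@]1(COC(=O)c1ccccc1)/C=C/C=O)(c1ccccc1)c1ccccc1 | intermediate
16 | benzoyl bromide | O=C(Br)c1ccccc1 | starting material
17 | 1,2-adduct, 1-bromoallyl benzoate at C4 (not isolated) | CC(C)(C)[Si](OC[C@@H]1OC(C)(C)O[C@]1(COC(=O)c1ccccc1)/C=C/C(Br)OC(=O)c1ccccc1)(c1ccccc1)c1ccccc1 | intermediate
18 | C2 bromide / C3=C4 enol benzoate, O5-TBDPS (one isomer drawn) | CC(C)(C)[Si](OC[C@@H]1OC(C)(C)O[C@]1(COC(=O)c1ccccc1)[C@@H](Br)/C=C/OC(=O)c1ccccc1)(c1ccccc1)c1ccccc1 | intermediate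
19 | C2 bromide / enol benzoate, C5 alcohol (one isomer drawn) | OC[C@@H]1OC(C)(C)O[C@]1(COC(=O)c1ccccc1)[C@@H](Br)/C=C/OC(=O)c1ccccc1 | intermediate
20 | bromo enol benzoate aldehyde with C1/C6 acetonide (one isomer drawn) | O=C[C@@H]1OC(C)(C)O[C@]1(COC(=O)c1ccccc1)[C@@H](Br)/C=C/OC(=O)c1ccccc1 | intermediate
21 | γ-benzoyloxyallylindium dibromide from 20 (drawn as the simplest trivalent-indium form; not isolated) | O=C[C@@H]1OC(C)(C)O[C@]1(COC(=O)c1ccccc1)C([In](Br)Br)/C=C/OC(=O)c1ccccc1 | intermediate
22 | 1,6-O-isopropylidene acetal of 23 | O=C(OC[C@@]12C=C[C@@H](OC(=O)c3ccccc3)[C@@H](O)[C@@H]1OC(C)(C)O2)c1ccccc1 | intermediate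
23 | [(1S,4R,5S,6S)-4-(benzoyloxy)-1,5,6-trihydroxycyclohex-2-en-1-yl]methyl benzoate | O=C(OC[C@@]1(O)C=C[C@@H](OC(=O)c2ccccc2)[C@@H](O)[C@@H]1O)c1ccccc1 | target

## Step count and least certain steps

Total step count: 12. Longest linear sequence: 12 steps (1 → 23); compounds 2, 6, 8, 10, 12 and 16 are purchased.

**Step 11 (key step).**
- What may go wrong: reductive β-elimination of O1 from the C2-metallated allylindium (opening of the dioxolane to a dienyl benzoate) may compete with ring closure. Facial selectivity may be poor at C5 (chelated instead of dipole-opposed aldehyde) or at C4 (open instead of closed transition state). The O4 benzoate may transfer to the new cis O5 alkoxide. First levers within the step are zinc in aqueous NH4Cl or CrCl2 in THF.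
- Fallback (known chemistry, intermolecular addition then metathesis), from 7 back to 23: 7 would be methylenated with Ph3P=CH2 to the vinyl diol F1, silylated at O5 to F2, benzoylated at O1′ to F3, desilylated to the alcohol F4 and oxidised to the vinyl aldehyde F5. Aqueous acid would then remove the acetonide to give the dihydroxy aldehyde F6. Indium-mediated addition of 3-bromo-1-propenyl benzoate F7 (made from acrolein and 16) in aqueous solvent is the established intermolecular reaction. With a free α-hydroxyl it is known to favour the erythro relation between the two new centres and the threo relation to the α-carbinol, which is the C4/C5/C6 pattern needed, and would give the diene F8. Ring-closing metathesis of F8 with the second-generation Grubbs catalyst, RuCl2(=CHPh)(H2IMes)(PCy3), would form C2=C3 and give 23 directly.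

**Step 8.**
- What may go wrong: the ketal may be cleaved by the acyl bromide/Lewis acid pair, the allylic shift of bromide to the hindered C2 may be incomplete, and the labile bromide may be lost in the two handling steps that follow.
- Fallback (bromide from an alcohol, enol ester from an alkyne), from 7 back to 18: ethynylmagnesium bromide would add to 7 to give the alkynyl triol F9. O5 silylation would give F10 and O1′ benzoylation F11. Ruthenium-catalysed anti-Markovnikov addition of benzoic acid to the terminal alkyne, with Ru(η3-2-methylallyl)2(dppb), would give the γ-hydroxy (Z)-enol benzoate F12. Appel bromination (CBr4, PPh3) would then give 18 as its isomer mixture without any acyl bromide or Lewis acid.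

**Step 4.**
- What may go wrong: olefination of the hindered, α-quaternary lactol may be slow, and the β-alkoxide may undergo retro-aldol loss of formaldehyde under the basic ylide conditions.
- Fallback (organolithium addition in place of olefination), from 7 back to 15: (Z)-2-ethoxyvinyllithium (from (Z)-1-bromo-2-ethoxyethene and t-BuLi, −78 °C) would add to 7 to give the hydroxy enol ether triol F13. O5 silylation would give F14 and O1′ benzoylation F15. Mild aqueous acid would then convert the β-hydroxy enol ether into the (E)-enal 15 with loss of ethanol and water.

**Step 5.**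
- What may go wrong: discrimination between the two primary hydroxyls may be insufficient, giving regioisomeric and bis-silyl ethers.
- Fallback (differentiation by functional-group type, not by hindrance), from 7 back to 11: the C1′ hydroxyl would be silylated at the lactol stage, where the only other hydroxyl is anomeric, to give the TBS ether F16. Wittig olefination as in step 4 would give F17, in which O5 is the only free hydroxyl. TBDPS protection would give F18, and selective cleavage of the primary TBS ether (HF·pyridine/pyridine, THF, 0 °C) would return 11.

## Further compounds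

F1 | step 11 | [(4S,5S)-4-ethenyl-2,2-dimethyl-1,3-dioxolane-4,5-diyl]dimethanol | OC[C@@H]1OC(C)(C)O[C@]1(CO)C=C
F2 | step 11 | O5-TBDPS ether of F1 | CC(C)(C)[Si](OC[C@@H]1OC(C)(C)O[C@]1(CO)C=C)(c1ccccc1)c1ccccc1
F3 | step 11 | O1′-benzoate of F2 | CC(C)(C)[Si](OC[C@@H]1OC(C)(C)O[C@]1(COC(=O)c1ccccc1)C=C)(c1ccccc1)c1ccccc1
F4 | step 11 | [(4S,5S)-4-ethenyl-5-(hydroxymethyl)-2,2-dimethyl-1,3-dioxolan-4-yl]methyl benzoate | OC[C@@H]1OC(C)(C)O[C@]1(COC(=O)c1ccccc1)C=C
F5 | step 11 | [(4S,5R)-4-ethenyl-5-formyl-2,2-dimethyl-1,3-dioxolan-4-yl]methyl benzoate | O=C[C@@H]1OC(C)(C)O[C@]1(COC(=O)c1ccccc1)C=C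
F6 | step 11 | (2S,3R)-2-ethenyl-2,3-dihydroxy-4-oxobutyl benzoate | O=C[C@H](O)[C@@](O)(COC(=O)c1ccccc1)C=C
F7 | step 11 | 3-bromoprop-1-enyl benzoate (E drawn, E/Z mixture) | BrC/C=C/OC(=O)c1ccccc1
F8 | step 11 | (2S,3S,4S,5R)-5-(benzoyloxy)-2-ethenyl-2,3,4-trihydroxyhept-6-en-1-yl benzoate | O=C(OC[C@@](O)(C=C)[C@@H](O)[C@H](O)[C@H](OC(=O)c1ccccc1)C=C)c1ccccc1
F9 | step 8 | 1-[(4R,5S)-4,5-bis(hydroxymethyl)-2,2-dimethyl-1,3-dioxolan-4-yl]prop-2-yn-1-ol (carbinol epimers) | OC[C@@H]1OC(C)(C)O[C@]1(CO)C(O)C#C
F10 | step 8 | O5-TBDPS ether of F9 | CC(C)(C)[Si](OC[C@@H]1OC(C)(C)O[C@]1(CO)C(O)C#C)(c1ccccc1)c1ccccc1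
F11 | step 8 | O1′-benzoate of F10 | CC(C)(C)[Si](OC[C@@H]1OC(C)(C)O[C@]1(COC(=O)c1ccccc1)C(O)C#C)(c1ccccc1)c1ccccc1
F12 | step 8 | γ-hydroxy (Z)-enol benzoate from F11 | CC(C)(C)[Si](OC[C@@H]1OC(C)(C)O[C@]1(COC(=O)c1ccccc1)C(O)/C=C\OC(=O)c1ccccc1)(c1ccccc1)c1ccccc1
F13 | step 4 | (Z)-3-ethoxy-1-[(4R,5S)-4,5-bis(hydroxymethyl)-2,2-dimethyl-1,3-dioxolan-4-yl]prop-2-en-1-ol (carbinol epimers) | OC[C@@H]1OC(C)(C)O[C@]1(CO)C(O)/C=C\OCC
F14 | step 4 | O5-TBDPS ether of F13 | CC(C)(C)[Si](OC[C@@H]1OC(C)(C)O[C@]1(CO)C(O)/C=C\OCC)(c1ccccc1)c1ccccc1
F15 | step 4 | O1′-benzoate of F14 | CC(C)(C)[Si](OC[C@@H]1OC(C)(C)O[C@]1(COC(=O)c1ccccc1)C(O)/C=C\OCC)(c1ccccc1)c1ccccc1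
F16 | step 5 | 2-C-[(tert-butyldimethylsilyloxy)methyl]-2,3-O-isopropylidene-L-erythrofuranose | OC1OC[C@@H]2OC(C)(C)O[C@]12CO[Si](C)(C)C(C)(C)C
F17 | step 5 | {(4S,5S)-5-(hydroxymethyl) dioxolane with 4-CH2OTBS and 4-[(Z)-2-(1,3-dioxolan-2-yl)ethenyl]} | OC[C@@H]1OC(C)(C)O[C@]1(CO[Si](C)(C)C(C)(C)C)/C=C\C1OCCO1
F18 | step 5 | O5-TBDPS ether of F17 | CC(C)(C)[Si](OC[C@@H]1OC(C)(C)O[C@]1(CO[Si](C)(C)C(C)(C)C)/C=C\C1OCCO1)(c1ccccc1)c1ccccc1
A1 | alternative 1 | bromobenzene | Brc1ccccc1
A2 | alternative 1 | (1S,2S)-3-bromocyclohexa-3,5-diene-1,2-diol | BrC1=CC=C[C@H](O)[C@@H]1O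
A3 | alternative 2 | 3-hydroxy-2H-pyran-2-one | O=C1OC=CC=C1O
A4 | alternative 2 | (E)-hex-3-ene-2,5-dione | CC(=O)/C=C/C(C)=O
A5 | alternative 2 | 7,8-trans-diacetyl-4-hydroxy-2-oxabicyclo[2.2.2]oct-5-en-3-one (C8 acetyl on the alkene-bridge side) | O=C2[C@@]1(O)C=C[C@@H](O2)[C@@H](C(C)=O)[C@@H]1C(C)=O
A6 | alternative 3 | (1-hydroxy-4-oxocyclohexa-2,5-dien-1-yl)methyl benzoate | O=C1C=CC(O)(COC(=O)c2ccccc2)C=C1
A7 | alternative 3 | 5,6-epoxy-4-(benzoyloxymethyl)-4-hydroxycyclohex-2-enone (epoxide syn to hydroxyl) | O=C(OC[C@@]1(O)C=CC(=O)[C@@H]3O[C@H]13)c1ccccc1
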